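**Retrosynthetic overview**
1. Last disconnection: endo, OH-syn Diels–Alder between the exocyclic alkene of dioxanone 10 and the diene C(CH3)=C(OH)–C(acyl)=CH of a sorbicillinol-type dienone released from 21. This closes the bicyclo[2.2.2]octane and sets both bridgeheads and the spiro carbon.
2. The carbocycle C(=O)–C(CH3)–C(=O)–C(CH3)(OH)–CH–C(acyl) (the six-membered ring carrying both methyl groups) is made by two-carbon ring expansion of cyclobutenone 16 with ynone 19, which is generated in the same flask from alcohol 18: 4π opening to a vinylketene, then [4+2].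
3. Enabling feature: in that ring, the enolised C=O next to the acyl-bearing carbon, the C–CH3, the second C–O and the C(CH3)(O) carbon are four contiguous carbons with exactly the oxygen pattern of a squarate-derived 4-oxy-3-alkoxy-2-methylcyclobutenone. The remaining CH and C(acyl) carbons are the two carbons of a terminal ynone, and the fully substituted C(CH3)(O) carbon blocks aromatisation.
4. Fragments: 10 from (−)-shikimic acid (4,5-diacetal, inversion at C3, O–H insertion/methylenation, lactonisation); 16 from di-tert-butyl squarate (two MeLi additions); 18 from sorbaldehyde.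
5. Ring order: cyclohexene (chiral pool) → dioxanone → cyclobutenone → six-membered carbocycle (ring expansion) → bicyclo[2.2.2]octane (Diels–Alder).

Key step: step 11

Remark on stereochemistry: the cyclohexene unit of the target has the configuration of shikimic acid at C4 and C5 and the inverted configuration at C3 (shikimate numbering), so natural (−)-shikimic acid is used with one inversion.
Remark on the quinol centre: the ring expansion gives the quinol carbon as a racemate. Dienone 21 is therefore used in excess, and the enantiopure dienophile 10 is expected to take the (R)-enantiomer in step 12; diastereomers from the other enantiomer are removed by chromatography.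
Remark on tautomers: the β-triketone of the target is one of several rapidly interconverting enol tautomers; the route delivers this equilibrium mixture.

Step 1
Reactants: 1 (−)-shikimic acid
Product: 2 methyl shikimate 4,5-butane-2,3-diacetal (3-OH free; acetal carbons S,S with both OMe axial)
Conditions: butane-2,3-dione, HC(OMe)3, CSA (cat.), MeOH, reflux
Reagents that add atoms: butane-2,3-dione CC(=O)C(C)=O; methanol CO; trimethyl orthoformate COC(OC)OC
Why: Fischer esterification and butane-2,3-diacetal formation occur under the same acidic methanolic conditions; the diacetal is selective for the trans-diequatorial 4,5-diol and its two acetal centres are set thermodynamically by the double anomeric effect.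

Step 2
Reactants: 2 methyl shikimate 4,5-butane-2,3-diacetal
Product: 3 methyl 3-epi-shikimate 4,5-butane-2,3-diacetal 3-(4-nitrobenzoate)
Conditions: 4-O2NC6H4CO2H, PPh3, DIAD, THF, 0 °C → rt
Reagents that add atoms: 4-nitrobenzoic acid O=C(O)c1ccc(cc1)[N+](=O)[O-]
Why: Mitsunobu reaction; SN2 displacement of the activated allylic C3 oxygen by the carboxylate inverts C3 and gives the 3,4-trans arrangement needed in the target.

Step 3
Reactants: 3 methyl 3-epi-shikimate 4,5-butane-2,3-diacetal 3-(4-nitrobenzoate)
Product: 4 methyl 3-epi-shikimate 4,5-butane-2,3-diacetal (free 3-OH, all-trans)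
Conditions: K2CO3 (cat.), MeOH, 0 °C
Reagents that add atoms: none
Why: Base-catalysed methanolysis removes the activated aryl ester; the ring methyl ester only exchanges with the solvent and no stereocentre is touched.

Step 4
Reactants: 5 trimethyl phosphonoacetate
Product: 6 trimethyl diazophosphonoacetate
Conditions: 4-acetamidobenzenesulfonyl azide, DBU, MeCN, 0 °C → rt
Reagents that add atoms: 4-acetamidobenzenesulfonyl azide CC(=O)Nc1ccc(cc1)S(=O)(=O)N=[N+]=[N-]
Why: Regitz diazo transfer to a doubly activated methylene group.

Step 5
Reactants: 4 methyl 3-epi-shikimate 4,5-butane-2,3-diacetal; 6 trimethyl diazophosphonoacetate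
Product: 7 methyl 3-epi-shikimate 4,5-butane-2,3-diacetal 3-O-[(dimethoxyphosphoryl)(methoxycarbonyl)methyl] ether (epimer mixture at the new CH)
Conditions: Rh2(OAc)4 (2 mol %), PhMe, 80 °C, slow addition of 6
Reagents that add atoms: none
Why: Rhodium carbenoid O–H insertion into the only free hydroxyl; the C3–O bond is not broken, so C3 keeps its configuration, and the new phosphonate-bearing centre is removed in step 6.

Step 6
Reactants: 7 methyl 3-epi-shikimate 4,5-butane-2,3-diacetal 3-O-[(dimethoxyphosphoryl)(methoxycarbonyl)methyl] ether
Product: 8 methyl 3-epi-shikimate 4,5-butane-2,3-diacetal 3-O-[1-(methoxycarbonyl)vinyl] ether (enol pyruvate ether)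
Conditions: LiN(SiMe3)2, THF, −78 °C; then HCHO (gas), −78 → 0 °C
Reagents that add atoms: formaldehyde C=O
Why: Horner–Wadsworth–Emmons olefination of the α-alkoxy phosphonoacetate with formaldehyde gives the 1,1-disubstituted alkene; no stereocentre is formed.

Step 7
Reactants: 8 methyl 3-epi-shikimate 4,5-butane-2,3-diacetal 3-O-[1-(methoxycarbonyl)vinyl] ether
Product: 10 methyl (3S,4S,5R)-5-hydroxy-3,4-(1-methylidene-2-oxoethane-1,2-diyldioxy)cyclohex-1-ene-1-carboxylate (trans-fused 3-methylidene-1,4-dioxan-2-one; ether O on C3; lactone O on C4), via enolpyruvyl diol 9 (not isolated)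
Conditions: TFA/H2O (9:1), CH2Cl2, 0 °C → rt; evaporate; then CSA (cat.), PhMe, 5 Å MS, 80 °C
Reagents that add atoms: none
Why: Acid hydrolysis of the diacetal followed by acid-catalysed lactonisation (transesterification) of the C4 hydroxyl onto the neighbouring α-alkoxyacrylate ester, which closes a six-membered ring whereas the C5 hydroxyl would need a seven-membered one.

Step 8
Reactants: 11 di-tert-butyl squarate
Product: 14 3-tert-butoxy-4-methylcyclobut-3-ene-1,2-dione, via lithium alkoxide 12 (not isolated), via trifluoroacetate 13 (not isolated)
Conditions: MeLi, THF, −78 °C; then (CF3CO)2O, −78 °C → rt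
Reagents that add atoms: methyllithium [Li]C
Why: 1,2-Addition of MeLi to the squarate ester and anhydride-induced ionisation/rearrangement of the adduct with loss of one tert-butyl group is the standard route to 3-alkoxy-4-alkylcyclobutenediones.

Step 9
Reactants: 14 3-tert-butoxy-4-methylcyclobut-3-ene-1,2-dione
Product: 16 3-tert-butoxy-2,4-dimethyl-4-(trimethylsilyloxy)cyclobut-2-en-1-one (racemic), via lithium alkoxide 15 (not isolated)
Conditions: MeLi, THF, −78 °C; then Me3SiCl, −78 → 0 °C
Reagents that add atoms: methyllithium [Li]C; chlorotrimethylsilane C[Si](C)(C)Cl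
Why: 1,2-Addition of MeLi goes to the ketone-like carbonyl next to the C–OtBu carbon (the other carbonyl is a deactivated vinylogous ester), and the alkoxide is silylated in situ; the tertiary carbinol centre forms as a racemate.

Step 10
Reactants: 17 (2E,4E)-hexa-2,4-dienal (sorbaldehyde)
Product: 18 (4E,6E)-octa-4,6-dien-1-yn-3-ol (racemic)
Conditions: HC≡CMgBr, THF, −78 → 0 °C; aq NH4Cl
Reagents that add atoms: ethynylmagnesium bromide C#C[Mg]Br
Why: Grignard 1,2-addition to the dienal; the carbinol centre is removed in step 11.

Step 11
Reactants: 16 3-tert-butoxy-2,4-dimethyl-4-(trimethylsilyloxy)cyclobut-2-en-1-one; 18 (4E,6E)-octa-4,6-dien-1-yn-3-ol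
Product: 21 5-tert-butoxy-2-[(2E,4E)-hexa-2,4-dienoyl]-4,6-dimethyl-4-(trimethylsilyloxy)cyclohexa-2,5-dien-1-one (racemic), via ynone 19 (not isolated), via vinylketene 20 (not isolated)
Conditions: MnO2 (10 equiv), PhMe, rt; filter (Celite/MgSO4) onto 4 Å MS; then 16, BHT (cat.), PhMe (0.2 M), 110 °C; 18 in threefold excess over 16
Reagents that add atoms: none
Why: Proposed new method: MnO2 first oxidises the doubly activated (allylic and propargylic) alcohol 18 to ynone 19, which is carried on as a dried filtrate because terminal dienyl ynones polymerise on concentration, and heating should then open cyclobutenone 16 by conrotatory 4π electrocyclic cleavage of its C1–C4 bond (OSiMe3 rotating outward) to vinylketene 20, whose enol-ether carbon C4 is nucleophilic and whose ketene carbon is electrophilic, so that it should add across 19 in a polarity-matched, asynchronous [4+2] cycloaddition (C4 to the terminal alkyne CH, ketene carbon to the acyl-bearing alkyne carbon); the closest known reaction types are the [4+2] cycloadditions of (trialkylsilyl)vinylketenes with activated alkynes and the Ni(COD)2-catalysed ring expansion of cyclobutenones with alkynes to phenols. The only ring closed is the six-membered carbocycle, formed in an intermolecular [4+2] mode in which the four ring carbons of 16 are kept and the two alkyne carbons are inserted between C1 and C4, a net two-carbon ring expansion. The new stereocentre C(CH3)(OSiMe3) forms without control as a racemate, and its sense is selected in step 12 by the enantiopure dienophile. The step needs regioselectivity, which the 3-alkoxy donor of 20 (activating C4) and the acceptor polarisation of 19 should secure, and [4+2] rather than ketene [2+2], which should hold because electron-poor alkynes are poor ketenophiles. Ring opening is reversible, so vinylketene that is not trapped returns to 16, and the fully substituted C4 prevents aromatisation, so the product stays at the dienone level. The tert-butyl and trimethylsilyl groups are temporary locks that stop the dioxygenated vinylketene from tautomerising to an acylketene; both are removed in step 12.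

Step 12
Reactants: 21 5-tert-butoxy-2-[(2E,4E)-hexa-2,4-dienoyl]-4,6-dimethyl-4-(trimethylsilyloxy)cyclohexa-2,5-dien-1-one; 10 methylidene dioxanone lactone
Product: 23 target CNP0259039.2, via sorbicillinol 22 (not isolated)
Conditions: TFA (10 equiv), CH2Cl2, 0 °C, slow addition of racemic 21 (2.5 equiv) to 10; then rt; aq NaHCO3
Reagents that add atoms: none
Why: TFA removes the tert-butyl and trimethylsilyl groups to release sorbicillinol 22, whose 2,4-dienone tautomer should undergo a Diels–Alder reaction with the enol-ether-like exocyclic alkene of 10 (CH2 to the C–H diene terminus, the oxygenated carbon to the C–CH3 terminus, lactone carbonyl endo, approach on the diene face that carries the tertiary OH), which sets both bridgeheads and the spiro carbon, while 10 should take the (R)-quinol from the racemate because only that enantiomer can combine the endo, OH-syn approach with the face of the exocyclic alkene that is anti to the axial C–H of the lactone-oxygen-bearing carbon (kinetic resolution).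

**Compound list**
1 | (−)-shikimic acid | O[C@@H]1C=C(C(=O)O)C[C@@H](O)[C@@H]1O | starting material
2 | methyl shikimate 4,5-butane-2,3-diacetal | O[C@@H]1C=C(C(=O)OC)C[C@H]2O[C@](C)(OC)[C@@](C)(OC)O[C@H]12 | intermediate
3 | methyl 3-epi-shikimate 4,5-butane-2,3-diacetal 3-(4-nitrobenzoate) | O=C(O[C@H]1C=C(C(=O)OC)C[C@H]2O[C@](C)(OC)[C@@](C)(OC)O[C@H]12)c1ccc(cc1)[N+](=O)[O-] | intermediate
4 | methyl 3-epi-shikimate 4,5-butane-2,3-diacetal | O[C@H]1C=C(C(=O)OC)C[C@H]2O[C@](C)(OC)[C@@](C)(OC)O[C@H]12 | intermediate
5 | trimethyl phosphonoacetate | COC(=O)CP(=O)(OC)OC | starting material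
6 | trimethyl diazophosphonoacetate | COC(=O)C(=[N+]=[N-])P(=O)(OC)OC | intermediate
7 | methyl 3-epi-shikimate 4,5-butane-2,3-diacetal 3-O-[(dimethoxyphosphoryl)(methoxycarbonyl)methyl] ether (epimer mixture at CH–P) | COC(=O)C(O[C@H]1C=C(C(=O)OC)C[C@H]2O[C@](C)(OC)[C@@](C)(OC)O[C@H]12)P(=O)(OC)OC | intermediate
8 | methyl 3-epi-shikimate 4,5-butane-2,3-diacetal 3-O-[1-(methoxycarbonyl)vinyl] ether | C=C(O[C@H]1C=C(C(=O)OC)C[C@H]2O[C@](C)(OC)[C@@](C)(OC)O[C@H]12)C(=O)OC | intermediate
9 | methyl (3S,4S,5R)-4,5-dihydroxy-3-[1-(methoxycarbonyl)vinyloxy]cyclohex-1-ene-1-carboxylate | C=C(O[C@H]1C=C(C(=O)OC)C[C@@H](O)[C@@H]1O)C(=O)OC | intermediate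
10 | methyl (3S,4S,5R)-5-hydroxy-3,4-(1-methylidene-2-oxoethane-1,2-diyldioxy)cyclohex-1-ene-1-carboxylate (methylidene dioxanone lactone) | C=C1O[C@H]2C=C(C(=O)OC)C[C@@H](O)[C@@H]2OC1=O | intermediate
11 | di-tert-butyl squarate | CC(C)(C)OC1=C(OC(C)(C)C)C(=O)C1=O | starting material
12 | lithium 2,3-di-tert-butoxy-1-methyl-4-oxocyclobut-2-en-1-olate | CC1([O-])C(OC(C)(C)C)=C(OC(C)(C)C)C1=O.[Li+] | intermediate
13 | 2,3-di-tert-butoxy-1-methyl-4-oxocyclobut-2-en-1-yl trifluoroacetate | CC1(OC(=O)C(F)(F)F)C(OC(C)(C)C)=C(OC(C)(C)C)C1=O | intermediate
14 | 3-tert-butoxy-4-methylcyclobut-3-ene-1,2-dione | CC1=C(OC(C)(C)C)C(=O)C1=O | intermediate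
15 | lithium 2-tert-butoxy-1,3-dimethyl-4-oxocyclobut-2-en-1-olate | CC1=C(OC(C)(C)C)C(C)([O-])C1=O.[Li+] | intermediate
16 | 3-tert-butoxy-2,4-dimethyl-4-(trimethylsilyloxy)cyclobut-2-en-1-one (racemic) | CC1=C(OC(C)(C)C)C(C)(O[Si](C)(C)C)C1=O | intermediate
17 | (2E,4E)-hexa-2,4-dienal | C/C=C/C=C/C=O | starting material
18 | (4E,6E)-octa-4,6-dien-1-yn-3-ol (racemic) | C/C=C/C=C/C(O)C#C | intermediate
19 | (4E,6E)-octa-4,6-dien-1-yn-3-one | C/C=C/C=C/C(=O)C#C | intermediate
20 | (3Z)-3-tert-butoxy-2-methyl-4-(trimethylsilyloxy)penta-1,3-dien-1-one (vinylketene) | O=C=C(C)/C(OC(C)(C)C)=C(\C)O[Si](C)(C)C | intermediate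
21 | 5-tert-butoxy-2-[(2E,4E)-hexa-2,4-dienoyl]-4,6-dimethyl-4-(trimethylsilyloxy)cyclohexa-2,5-dien-1-one (racemic) | C/C=C/C=C/C(=O)C1=CC(C)(O[Si](C)(C)C)C(OC(C)(C)C)=C(C)C1=O | intermediate
22 | sorbicillinol, 4-[(2E,4E)-hexa-2,4-dienoyl]-3,6-dihydroxy-2,6-dimethylcyclohexa-2,4-dien-1-one (racemic; the R enantiomer is consumed productively) | C/C=C/C=C/C(=O)C1=CC(C)(O)C(=O)C(C)=C1O | intermediate
23 | target CNP0259039.2 (endo, OH-syn spiro adduct) | C/C=C/C=C/C(O)=C1/C(=O)[C@@]2(C)C(=O)[C@](C)(O)[C@@H]1C[C@]21O[C@H]2C=C(C(=O)OC)C[C@@H](O)[C@@H]2OC1=O | target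

Total step count: 12. Longest linear sequence: 7 steps (steps 1, 2, 3, 5, 6, 7, 12).

**Steps most likely to fail**

Step 11. The vinylketene may be consumed by a [1,5]-hydrogen shift from its inward methyl group or by oligomerisation before the ynone intercepts it, or the ynone may polymerise at 110 °C. The fallback sets out from 16 and from the dried filtrate of ynone 19 made as in step 11, and replaces the uncatalysed pericyclic sequence by metal-mediated C–C bond activation: Ni(COD)2 (10 mol %) in THF at 0 °C → rt. Zerovalent nickel should insert into the acyl–C4 bond of 16, the alkyne of 19 should insert into the resulting nickelacycle, and reductive elimination closes the six-membered ring. This is the known nickel-catalysed cyclobutenone–alkyne ring expansion; it runs at room temperature without free ketene. The route is rejoined at 21, and this path makes no compound outside the list (F0).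

Step 12. The chiral dienophile may discriminate poorly between the two quinol enantiomers, endo/exo selectivity may be low, and dimerisation of the liberated quinol may compete; the result would be diastereomer mixtures that are hard to separate. The fallback sets out from 21 and moves the resolution ahead of the fragment union: preparative HPLC on a chiral stationary phase should give the (4R)-dienone F1. F1 (1.2 equiv) is then added slowly to 10 under the TFA conditions of step 12, so that only matched cycloaddition modes are available. The route is rejoined at 23.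

Step 7. The acid-sensitive enol ether may hydrolyse or oligomerise during the forcing acidic lactonisation, or ring closure may stay incomplete. The fallback sets out from 7 and builds the lactone before the exocyclic alkene exists: TFA/H2O, then CSA in PhMe at 80 °C, should give the α-phosphono lactone F2. A Horner–Wadsworth–Emmons reaction of F2 (LiN(SiMe3)2, 2.1 equiv, THF, −78 °C; then HCHO) then installs the methylidene group under mild basic conditions. The route is rejoined at 10.

**Further compounds**
F0 | step 11 | none | none
F1 | step 12 | (4R)-5-tert-butoxy-2-[(2E,4E)-hexa-2,4-dienoyl]-4,6-dimethyl-4-(trimethylsilyloxy)cyclohexa-2,5-dien-1-one | C/C=C/C=C/C(=O)C1=C[C@@](C)(O[Si](C)(C)C)C(OC(C)(C)C)=C(C)C1=O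
F2 | step 7 | methyl (3S,4S,5R)-3,4-[1-(dimethoxyphosphoryl)-2-oxoethane-1,2-diyldioxy]-5-hydroxycyclohex-1-ene-1-carboxylate (α-phosphono lactone, epimer mixture at CH–P) | COP(=O)(OC)C1O[C@H]2C=C(C(=O)OC)C[C@@H](O)[C@@H]2OC1=O
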